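**Retrosynthetic overview**
- The 1,2-dioxane is the only ring and is closed last: hemiketal ⇐ 3-methoxy-1,2-dioxane ⇐ 6-exo cycloperoxymercuration of an α-methoxy hydroperoxide made from a γ,δ-unsaturated methyl ketone.
- That ketone ⇐ carboxylic acid whose C4–C5 bond (target numbering) is made by an Ireland–Claisen [3,3] rearrangement of an allylic propionate; this key step also sets C4 and the E-trisubstituted alkene.
- Allylic alcohol ⇐ Felkin–Anh addition of isopropenylmagnesium bromide to an α-methyl aldehyde.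
- Aldehyde ⇐ Cu-catalysed coupling of Roche-ester-derived (S)-3-bromo-2-methylpropan-1-ol with a (Z)-styrenyl alkyl Grignard ⇐ B-alkyl Suzuki coupling.
- Stereochemical relay: bought C2' → carbinol → C4 → C6 → C3 (anomeric equilibration).

Assumption: (S)-3-bromo-2-methylpropan-1-ol and (Z)-β-bromostyrene are bought as catalogue compounds.

**Route**

Step 1
Reactants: 1 5-bromopent-1-ene; 2 (Z)-β-bromostyrene
Product: 4 [(1Z)-7-bromohept-1-en-1-yl]benzene, via B-alkyl-9-BBN 3 (not isolated)
Conditions: 9-BBN, THF, 0 °C→rt; then 2, Pd(dppf)Cl2 (3 mol%), K3PO4 (aq), DMF, rt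
Reagents that add atoms: none
Why: Anti-Markovnikov hydroboration followed by B-alkyl Suzuki–Miyaura coupling, which retains the Z geometry of the vinyl bromide while the primary alkyl bromide is inert to Pd(0) at room temperature.

Step 2
Reactants: 4 [(1Z)-7-bromohept-1-en-1-yl]benzene; 5 (2S)-3-bromo-2-methylpropan-1-ol
Product: 8 (2R,9Z)-2-methyl-10-phenyldec-9-en-1-ol, via Grignard reagent 6 (not isolated), via bromomagnesium alkoxide 7 (not isolated)
Conditions: 4, Mg, THF, rt; 5, MeMgBr, THF, −20 °C; then Li2CuCl4 (5 mol%), NMP, THF, −20 °C→rt; aq NH4Cl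
Reagents that add atoms: none
Why: Kochi-type copper-catalysed sp3–sp3 Grignard cross-coupling on the pre-formed magnesium alkoxide displaces the primary bromide and leaves untouched the methyl-bearing stereocentre bought with 5, which becomes C2' of the target.

Step 3
Reactants: 8 (2R,9Z)-2-methyl-10-phenyldec-9-en-1-ol
Product: 9 (2R,9Z)-2-methyl-10-phenyldec-9-enal
Conditions: TEMPO (10 mol%), PhI(OAc)2, CH2Cl2, rt
Reagents that add atoms: none
Why: TEMPO/PhI(OAc)2 oxidation stops at the aldehyde under non-basic conditions, so the α-stereocentre is not epimerised.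

Step 4
Reactants: 9 (2R,9Z)-2-methyl-10-phenyldec-9-enal
Product: 10 (3S,4R,11Z)-2,4-dimethyl-12-phenyldodeca-1,11-dien-3-ol
Conditions: CH2=C(CH3)MgBr, THF, −78 °C; aq NH4Cl; chromatography
Reagents that add atoms: isopropenylmagnesium bromide, CC(=C)[Mg]Br
Why: Grignard 1,2-addition under Felkin–Anh control by the α-methyl stereocentre gives mainly the 3,4-syn (3S) carbinol (expected about 3–4:1), and the diastereomers, which differ at adjacent centres, are separated by chromatography.

Step 5
Reactants: 10 (3S,4R,11Z)-2,4-dimethyl-12-phenyldodeca-1,11-dien-3-ol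
Product: 11 (3S,4R,11Z)-2,4-dimethyl-12-phenyldodeca-1,11-dien-3-yl propanoate
Conditions: (EtCO)2O, Et3N, DMAP (cat.), CH2Cl2, 0 °C→rt
Reagents that add atoms: propionic anhydride, CCC(=O)OC(=O)CC
Why: DMAP-catalysed acylation of the secondary allylic alcohol with retention at the carbinol centre.

Step 6
Reactants: 11 (3S,4R,11Z)-2,4-dimethyl-12-phenyldodeca-1,11-dien-3-yl propanoate
Product: 14 (2R,4E,6R,13Z)-2,4,6-trimethyl-14-phenyltetradeca-4,13-dienoic acid, via (E)-silyl ketene acetal 12 (not isolated), via trimethylsilyl ester 13 (not isolated)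
Conditions: LDA, TMSCl, Et3N, THF, −78 °C→rt, then 60 °C; 1 M HCl
Reagents that add atoms: none
Why: Ireland–Claisen [3,3]-sigmatropic rearrangement of the kinetic (E)-silyl ketene acetal through a chair transition state with the carbinol substituent equatorial forges the C2–C3 bond (C4–C5 of the target), transfers the carbinol chirality to the new (2R) methyl-bearing centre (expected at least 10:1) and delivers the (E)-trisubstituted alkene.

Step 7
Reactants: 14 (2R,4E,6R,13Z)-2,4,6-trimethyl-14-phenyltetradeca-4,13-dienoic acid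
Product: 15 (3R,5E,7R,14Z)-3,5,7-trimethyl-15-phenylpentadeca-5,14-dien-2-one
Conditions: MeLi (2.5 equiv), THF, −78→0 °C; inverse quench into aq NH4Cl
Reagents that add atoms: methyllithium, [Li]C
Why: Addition of methyllithium to the lithium carboxylate gives a dilithio gem-diolate that collapses to the methyl ketone only on work-up, so there is no over-addition and the α-centre is not enolised.

Step 8
Reactants: 15 (3R,5E,7R,14Z)-3,5,7-trimethyl-15-phenylpentadeca-5,14-dien-2-one
Product: 16 (3R,5E,7R,14Z)-2-hydroperoxy-2-methoxy-3,5,7-trimethyl-15-phenylpentadeca-5,14-diene (both C2 epimers)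
Conditions: urea·H2O2, Sc(OTf)3 (10 mol%), MeOH, rt
Reagents that add atoms: urea–hydrogen peroxide, OO.NC(N)=O; methanol, CO
Why: Lewis-acid-catalysed perketalisation turns the ketone into the α-methoxy hydroperoxide, which places the peroxide nucleophile on the future C3 without touching either alkene.

Step 9
Reactants: 16 (3R,5E,7R,14Z)-2-hydroperoxy-2-methoxy-3,5,7-trimethyl-15-phenylpentadeca-5,14-diene
Product: 18 (4R,6S)-3-methoxy-3,4,6-trimethyl-6-[(2R,9Z)-2-methyl-10-phenyldec-9-en-1-yl]-1,2-dioxane (both C3 epimers), via organomercurial 17 (not isolated)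
Conditions: Hg(OAc)2, CH2Cl2, 0 °C→rt; then NaBH4, 3 M NaOH, 0 °C
Reagents that add atoms: none
Why: 6-exo Markovnikov cycloperoxymercuration adds the hydroperoxide anti to mercury at the more substituted alkene carbon through a chair transition state with the C4 methyl and the bulky mercurated side arm equatorial, which sets the quaternary C6 cis to C4 (6S, expected only about 3–4:1), and alkaline NaBH4 hydridodemercuration then leaves the O–O bond intact.

Step 10
Reactants: 18 (4R,6S)-3-methoxy-3,4,6-trimethyl-6-[(2R,9Z)-2-methyl-10-phenyldec-9-en-1-yl]-1,2-dioxane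
Product: 19 (3S,4R,6S)-3,4,6-trimethyl-6-[(2R,9Z)-2-methyl-10-phenyldec-9-en-1-yl]-1,2-dioxan-3-ol
Conditions: TFA (cat.), THF–H2O, 0 °C→rt; chromatography
Reagents that add atoms: water, O
Why: Mild acid-catalysed hydrolysis of the peroxyketal gives the hemiketal, whose C3 equilibrates through the hydroperoxy ketone to the anomerically favoured axial OH next to the equatorial C4 methyl (3S), and the minor C6 epimer and traces of C4 epimer are removed by chromatography.

**Compound list**
1 | 5-bromopent-1-ene | C=CCCCBr | starting material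
2 | (Z)-β-bromostyrene | Br/C=C\c1ccccc1 | starting material
3 | 9-(5-bromopentyl)-9-borabicyclo[3.3.1]nonane | BrCCCCCB1C2CCCC1CCC2 | intermediate
4 | [(1Z)-7-bromohept-1-en-1-yl]benzene | BrCCCCC/C=C\c1ccccc1 | intermediate
5 | (2S)-3-bromo-2-methylpropan-1-ol | C[C@H](CBr)CO | starting material
6 | [(6Z)-7-phenylhept-6-en-1-yl]magnesium bromide | Br[Mg]CCCCC/C=C\c1ccccc1 | intermediate
7 | bromomagnesium (2S)-3-bromo-2-methylpropan-1-olate | C[C@H](CBr)CO[Mg]Br | intermediate
8 | (2R,9Z)-2-methyl-10-phenyldec-9-en-1-ol | C[C@H](CCCCCC/C=C\c1ccccc1)CO | intermediate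
9 | (2R,9Z)-2-methyl-10-phenyldec-9-enal | C[C@H](CCCCCC/C=C\c1ccccc1)C=O | intermediate
10 | (3S,4R,11Z)-2,4-dimethyl-12-phenyldodeca-1,11-dien-3-ol | C[C@H](CCCCCC/C=C\c1ccccc1)[C@H](O)C(C)=C | intermediate
11 | (3S,4R,11Z)-2,4-dimethyl-12-phenyldodeca-1,11-dien-3-yl propanoate | C[C@H](CCCCCC/C=C\c1ccccc1)[C@H](OC(=O)CC)C(C)=C | intermediate
12 | (E)-O-trimethylsilyl ketene acetal of 11 (CH3 trans to OSiMe3, cis to the allylic oxygen) | C[C@H](CCCCCC/C=C\c1ccccc1)[C@H](OC(=C/C)\O[Si](C)(C)C)C(C)=C | intermediate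
13 | trimethylsilyl (2R,4E,6R,13Z)-2,4,6-trimethyl-14-phenyltetradeca-4,13-dienoate | C[C@H](CCCCCC/C=C\c1ccccc1)/C=C(C)/C[C@@H](C)C(=O)O[Si](C)(C)C | intermediate
14 | (2R,4E,6R,13Z)-2,4,6-trimethyl-14-phenyltetradeca-4,13-dienoic acid | C[C@H](CCCCCC/C=C\c1ccccc1)/C=C(C)/C[C@@H](C)C(O)=O | intermediate
15 | (3R,5E,7R,14Z)-3,5,7-trimethyl-15-phenylpentadeca-5,14-dien-2-one | C[C@H](CCCCCC/C=C\c1ccccc1)/C=C(C)/C[C@@H](C)C(C)=O | intermediate
16 | (3R,5E,7R,14Z)-2-hydroperoxy-2-methoxy-3,5,7-trimethyl-15-phenylpentadeca-5,14-diene (C2 epimers) | C[C@H](CCCCCC/C=C\c1ccccc1)/C=C(C)/C[C@@H](C)C(C)(OC)OO | intermediate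
17 | 6-[(1S,2R,9Z)-1-(acetoxymercurio)-2-methyl-10-phenyldec-9-en-1-yl]-3-methoxy-3,4,6-trimethyl-1,2-dioxane (ring geometry as in 18; C3 epimers) | C[C@H](CCCCCC/C=C\c1ccccc1)[C@H]([Hg]OC(C)=O)[C@@]1(C)C[C@@H](C)C(C)(OC)OO1 | intermediate
18 | (4R,6S)-3-methoxy-3,4,6-trimethyl-6-[(2R,9Z)-2-methyl-10-phenyldec-9-en-1-yl]-1,2-dioxane (C3 epimers) | C[C@H](CCCCCC/C=C\c1ccccc1)C[C@@]1(C)C[C@@H](C)C(C)(OC)OO1 | intermediate
19 | (3S,4R,6S)-3,4,6-trimethyl-6-[(2R,9Z)-2-methyl-10-phenyldec-9-en-1-yl]-1,2-dioxan-3-ol | C[C@H](CCCCCC/C=C\c1ccccc1)C[C@@]1(C)C[C@@H](C)[C@@](C)(O)OO1 | target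

**Totals and risks**

Total step count: 10. Longest linear sequence: 10 (steps 1 to 10; compound 5 enters at step 2 as bought).

Steps most likely to fail: 9, 6 and 4.

Step 9 is the weakest step. The C6 selectivity is modest, and the β-peroxy radical formed during demercuration can collapse to an epoxide. The fallback sets out from ketone 15 and comes back at target 19. A cobalt-catalysed Isayama–Mukaiyama hydroperoxysilylation (Co(thd)2, Et3SiH, O2, DCE, rt) puts the peroxide on the tertiary carbon by radical Markovnikov addition and gives (3R,7R,14Z)-3,5,7-trimethyl-15-phenyl-5-[(triethylsilyl)peroxy]pentadec-14-en-2-one F1 as a 1:1 mixture at C5. HF·pyridine in THF at 0 °C then removes the silyl group, and the freed hydroperoxide closes onto the ketone to give 19 and its C6 epimer, which are separated as ring diastereomers. This avoids mercury and the ketal hydrolysis, but gives no induction at C6. H-atom transfer to the styrene competes and has to be limited by running to partial conversion.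

Step 6 can lose stereochemical fidelity through imperfect enolate geometry or a competing boat transition state, and the resulting C4 epimer cannot be removed until the end. The fallback sets out from allylic alcohol 10 and comes back at ketone 15. An Eschenmoser–Claisen rearrangement with N,N-dimethylpropionamide dimethyl acetal (xylene, 140 °C) goes through an N,O-ketene acetal whose methyl group is held cis to the allylic oxygen by strain against NMe2. It gives (2R,4E,6R,13Z)-N,N,2,4,6-pentamethyl-14-phenyltetradeca-4,13-dienamide F2 with no enolate-geometry issue, and MeLi in THF converts this amide directly into 15.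

Step 4 may give a poor Felkin ratio. The fallback sets out from aldehyde 9 and comes back at alcohol 10. The unwanted epimer (3R,4R,11Z)-2,4-dimethyl-12-phenyldodeca-1,11-dien-3-ol F3, formed beside 10 and separated from it, is not discarded. Mitsunobu inversion with 4-nitrobenzoic acid (PPh3, DIAD, THF) gives (3S,4R,11Z)-2,4-dimethyl-12-phenyldodeca-1,11-dien-3-yl 4-nitrobenzoate F4, and K2CO3 in MeOH cleaves the ester to return 10. The carbinol configuration is thus corrected by invertive substitution and no longer depends on facial selectivity alone.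

**Further compounds**
F1 | step 9 | (3R,7R,14Z)-3,5,7-trimethyl-15-phenyl-5-[(triethylsilyl)peroxy]pentadec-14-en-2-one (C5 epimers) | C[C@H](CCCCCC/C=C\c1ccccc1)CC(C)(OO[Si](CC)(CC)CC)C[C@@H](C)C(C)=O
F2 | step 6 | (2R,4E,6R,13Z)-N,N,2,4,6-pentamethyl-14-phenyltetradeca-4,13-dienamide | C[C@H](CCCCCC/C=C\c1ccccc1)/C=C(C)/C[C@@H](C)C(=O)N(C)C
F3 | step 4 | (3R,4R,11Z)-2,4-dimethyl-12-phenyldodeca-1,11-dien-3-ol | C[C@H](CCCCCC/C=C\c1ccccc1)[C@@H](O)C(C)=C
F4 | step 4 | (3S,4R,11Z)-2,4-dimethyl-12-phenyldodeca-1,11-dien-3-yl 4-nitrobenzoate | C[C@H](CCCCCC/C=C\c1ccccc1)[C@H](OC(=O)c1ccc(cc1)[N+]([O-])=O)C(C)=C
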